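## Analysis of the target

The target is a cyclohexene cis-fused to an oxirane (a 7-oxabicyclo[4.1.0]hept-4-ene). In the locants used here for every compound, C1 is the quaternary oxirane carbon carrying the exocyclic C7 methylene as its benzoate, C2 is the carbinol carbon, C3 carries the second benzoate, C4=C5 is the alkene and C6 is the oxirane CH. There are four contiguous stereocentres, C1, C2, C3 and C6 (1R,2S,3S,6S in this numbering): the C2 hydroxyl and the C3 benzoate are cis to each other, and the oxirane oxygen lies on the opposite ring face, trans to both, so that C7 shares the face of the two oxygens. The sensitive functions are the vinyl oxirane (opened by acid, soft nucleophiles and zerovalent palladium), the allylic C3 benzoate, and the cis 2-hydroxy-3-benzoate pair, in which the acyl group can migrate under base. The difficulty lies in placing four differently dressed oxygens on five of the seven carbons, in building the quaternary stereocentre C1, and in putting the oxirane on C1–C6 rather than C4–C5, on the face away from the C2 and C3 oxygens. The strategy rests on reading the C1–C6 oxirane together with the C4=C5 alkene as the mono-oxide of a C1=C6–C5=C4 diene. Without the oxirane oxygen the ring is a cyclohexa-1,3-diene with a cis-diol at C2 and C3 and a carbon substituent on the diene terminus next to the diol, which is the pattern of the cis-dihydrodiol formed from bromobenzene by microbial dioxygenation, with the halogen at C1. An oxidant that approaches this diene anti to the two oxygens delivers oxygen to the face on which the oxirane oxygen of the target lies.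

## Retrosynthetic reasoning

**C2 O–Si bond (15 from 14).** The last operation only uncovers the C2 hydroxyl. It stays masked until the end because a free hydroxyl beside the C3 benzoate invites acyl migration, and beside the C1 alkoxide of the deoxygenation step it would interfere. A triethylsilyl ether is chosen because buffered fluoride removes it without opening the vinyl oxirane or touching the benzoates.

**C6–O bond of the oxirane (14 from 12).** The oxirane is opened at C6–O while C1–O is kept, and an oxygen is restored on C4, joined to the C1 oxygen as a peroxide; this gives endoperoxide 12 with the alkene at C5=C6. Cutting here and not at C1–O leaves the quaternary stereocentre untouched and makes oxirane formation intramolecular, so only the cis-fused ring on the face already carrying the oxygen can form. The forward reaction has to remove the C4 oxygen selectively with a trivalent phosphorus reagent and shift the alkene to C4=C5.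

**C1–O and C4–O bonds (12 from 10 and 11).** Both peroxide C–O bonds are cut at once, giving diene 10 and dioxygen 11 (used in its singlet state). This removes a ring and two stereocentres in one step and leads to a diene whose only stereocentres are C2 and C3. It is preferred to a direct epoxidation of 10 because a peracid would have to tell C1=C6 from C4=C5. The cycloaddition uses both alkenes, and the choice between them is postponed to the two peroxide oxygens, one on a quaternary and one on a secondary carbon. The forward reaction has to add 11 to the face anti to the C2 and C3 oxygens.

**Ester and silyl ether bonds of the diene (10 from 9; 9 from 6 and 7 through 8).** The C2 silyl ether is removed to give hydroxy dibenzoate 9, and the two ester C–O bonds are cut to triol 6 and benzoyl chloride 7. The forward benzoylation has to take the primary C7 hydroxyl (giving 8) and then the distal C3 hydroxyl, and leave the C2 hydroxyl, which is pseudoaxial and wedged between C1 and C3. The remaining hydroxyl is then capped with 2.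

**C1–C7 bond (6 from 5; 5 from 3 and 4).** The exocyclic carbon is detached at the sp2 carbon C1: Stille coupling of alkenyl bromide 3 with stannane 4. The bond is made at a trigonal carbon, so no stereochemical question arises, and it is made where the dihydrodiol carries its halogen. The diol travels through the coupling as bis(triethylsilyl) ether 3. Silyl ethers do not ionise with zerovalent palladium, as allylic esters would. Unlike an isopropylidene acetal they are removed by fluoride, so the acid-labile dienetriol 6 never meets aqueous acid.

**O–Si bonds (3 from 1 and 2).** Simple protection leads back to the microbial diol 1, which supplies the ring, the diene, the halogen handle at C1 and both oxygen stereocentres with the configuration of the target.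

## Alternatives that were turned down

**Alternative 1: ring and oxirane from one sulfur ylide addition.**
- Disconnection: the C1–C6 ring bond and the C6–O oxirane bond are cut together, leading to the open-chain C1 ketone A2, whose C6 terminus is a (Z)-allylic tetrahydrothiophenium salt.
- Forward key step: Cs2CO3 would form the allylic ylide at C6; this adds to the ketone, and the alkoxide expels the sulfide to give the tris-silyl epoxy triol A1.
- For: carbocycle, quaternary centre and oxirane arise in one step without photochemistry. C2 and C3 could be taken from the tartrate or sugar pool in either enantiomeric series. On both points it is stronger than a route tied to one microbial metabolite.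
- Against: nothing in the flexible chain of A2 forces the ylide onto the ketone face that puts O1 trans to the C2 oxygen. The ketone is α- and β-oxygenated, so carbonate can epimerise C2 or eliminate the C3 silyloxy group. The allylic ylide can also react through its γ-carbon, and the (Z)-alkene has to survive salt formation.
- After A1, three silyl ethers must be removed and C7 and C3 benzoylated selectively in the presence of the oxirane. That is the same differentiation problem as in the chosen route, but at the end and on a more fragile compound.
- Comparison: A2 alone would take about as many steps as the whole chosen route. The chosen strategy gives up the one-step ring and oxirane construction but works on a rigid ring with one blocked face, so both new stereocentres follow a predictable steric bias.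

**Alternative 2: Nozaki–Hiyama–Kishi closure of C3–C4 on a tartrate template.**
- Disconnection: the C3–C4 bond, leading to dioxolane A4, in which an acetonide spans O1 and O2 and which carries a C3 aldehyde and a (Z)-alkenyl iodide at C4.
- Forward key step: CrCl2 with catalytic NiCl2 would generate an alkenylchromium nucleophile that adds to the aldehyde and closes cyclohexenol A3, trans-fused to the acetonide.
- For: the reaction is chemoselective for aldehydes and tolerates the ester, acetal and ether groups. Every oxygen of A3 is in a different form (free C3 hydroxyl, C6 ether, O1/O2 acetal, C7 ester), so no selective acylation is needed; on this point it is stronger than the chosen route.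
- Against: the C3 carbinol configuration is created in the closure with little substrate bias. The quaternary C1 with its C6 side chain must first be built stereoselectively on the tartrate acetal.
- A3 is still far from the target: ester reduction, ether cleavage, sulfonylation of the C6 hydroxyl, acetal hydrolysis beside allylic oxygens, base closure of the oxirane with inversion at C6, and two benzoylations remain. The step count would be more than double, and CrCl2 is needed in large excess.
- Comparison: the chosen route accepts one selective benzoylation and in return makes the oxirane and the quaternary stereocentre in two steps from a diene bought with its stereocentres in place.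

**Alternative 3: Ferrier carbocyclisation forming C2–C3.**
- Disconnection: the C2–C3 bond, by an aldol-type closure, leading to the glucal-derived 2,3-unsaturated pyranoside A6 with an exocyclic enol chloroacetate.
- Forward key step: catalytic Hg(OCOCF3)2 in aqueous acetone would oxymercurate the enol ester; the ring opens to a C1 ketone and a (Z)-enal, and the α-mercurio ketone adds to the aldehyde to give cyclohexenone A5.
- For: the starting sugar is cheap and the carbocyclisation is dependable in the saturated series. In A5 the C2 oxygen (chloroacetate) and the C3 oxygen (free) are already distinguished, so benzoylation and a later mild dechloroacetylation would give the C2 hydroxyl / C3 benzoate pattern without any selectivity problem. On this point it is stronger than the chosen route.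
- Against: the open-chain (Z)-enal can isomerise to the (E)-enal, which cannot close. Two stereocentres (C2, C3) arise in the aldol step under modest control. A5 is one dehydration away from a cyclohexadienone that is the keto tautomer of a catechol ester.
- C1 is still a ketone, so C7 must be added and the quaternary carbinol and oxirane built afterwards (for example by methylenation, face-selective epoxidation and epoxide migration onto the C6 oxygen), each with its own stereochemical risk. A mercury salt is also needed.
- Comparison: the chosen route joins C7 to a trigonal C1 with no stereochemical question and obtains the oxirane directly from the cycloadduct.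

Key step: step 6

Assumption: diol 1 is taken as the commercial single (1S,2S) enantiomer from microbial oxidation of bromobenzene; its two oxygens already have the configuration of O2 and O3 of the target and no stereocentre of 1 is inverted anywhere in the route.

## Route

Step 1
Reactants: 1 (1S,2S)-3-bromocyclohexa-3,5-diene-1,2-diol; 2 chlorotriethylsilane
Product: 3 (5S,6S)-1-bromo-5,6-bis(triethylsilyloxy)cyclohexa-1,3-diene
Conditions: Et3SiCl (2.5 equiv), imidazole (5 equiv), DMF, 0 °C → rt
Reagents that add atoms: chlorotriethylsilane, CC[Si](Cl)(CC)CC
Why: Imidazole-promoted silylation of both secondary allylic hydroxyls under non-acidic conditions, which avoids dehydration of the dihydrodiol to a bromophenol. No stereocentre is touched, and the ethers can later be removed by fluoride instead of acid.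

Step 2
Reactants: 3 (5S,6S)-1-bromo-5,6-bis(triethylsilyloxy)cyclohexa-1,3-diene; 4 (tributylstannyl)methanol
Product: 5 [(5S,6R)-5,6-bis(triethylsilyloxy)cyclohexa-1,3-dien-1-yl]methanol
Conditions: Pd(PPh3)4 (5 mol %), Bu3SnCH2OH (1.3 equiv), 1,4-dioxane (degassed), 85 °C
Reagents that add atoms: (tributylstannyl)methanol, CCCC[Sn](CCCC)(CCCC)CO
Why: Stille coupling: zerovalent palladium inserts into the C1–Br bond, the hydroxymethyl group is transferred from tin in preference to butyl, and reductive elimination forms C1–C7 at a trigonal carbon. The silyl ethers are poor leaving groups, so the allylic C–O bonds are not ionised, and C2 and C3 are unaffected (the descriptor at the proximal carbon changes only through ligand priorities).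

Step 3
Reactants: 5 [(5S,6R)-5,6-bis(triethylsilyloxy)cyclohexa-1,3-dien-1-yl]methanol
Product: 6 (1S,2R)-3-(hydroxymethyl)cyclohexa-3,5-diene-1,2-diol
Conditions: Bu4NF (2.4 equiv), AcOH (2.4 equiv), THF, 0 °C → rt; concentration, filtration through Et3N-deactivated silica
Reagents that add atoms: none
Why: Fluoride-induced cleavage of both Si–O bonds through a pentacoordinate silicate; the acetic acid buffer keeps the medium near neutral. No mineral acid is present to ionise the doubly allylic C3–O bond and aromatise the triol.

Step 4
Reactants: 6 (1S,2R)-3-(hydroxymethyl)cyclohexa-3,5-diene-1,2-diol; 7 benzoyl chloride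
Product: 9 [(5S,6R)-5-(benzoyloxy)-6-hydroxycyclohexa-1,3-dien-1-yl]methyl benzoate, via primary monobenzoate 8 (not isolated)
Conditions: BzCl (1.05 equiv), pyridine/CH2Cl2, −40 °C; then BzCl (1.05 equiv), −40 → −15 °C
Reagents that add atoms: benzoyl chloride, O=C(Cl)c1ccccc1
Why: Pyridine-mediated acylation in order of accessibility: the primary C7 hydroxyl reacts first (8), then the distal C3 hydroxyl, which is pseudoequatorial and flanked by an unsubstituted vinyl CH. The C2 hydroxyl is pseudoaxial, wedged between C3 and the C1 carbon now bearing the benzoyloxymethyl group, and should remain free.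

Step 5
Reactants: 9 [(5S,6R)-5-(benzoyloxy)-6-hydroxycyclohexa-1,3-dien-1-yl]methyl benzoate; 2 chlorotriethylsilane
Product: 10 [(5S,6R)-5-(benzoyloxy)-6-(triethylsilyloxy)cyclohexa-1,3-dien-1-yl]methyl benzoate
Conditions: Et3SiCl (1.5 equiv), imidazole (3 equiv), 4-(dimethylamino)pyridine (cat.), CH2Cl2, 0 °C → rt
Reagents that add atoms: chlorotriethylsilane, CC[Si](Cl)(CC)CC
Why: Silylation of the one remaining secondary hydroxyl under mildly basic conditions. The cap blocks benzoyl migration from O3 to O2, removes a hydrogen-bond donor that could steer singlet oxygen to the wrong face, and adds bulk on the lower face next to C1.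

Step 6
Reactants: 10 [(5S,6R)-5-(benzoyloxy)-6-(triethylsilyloxy)cyclohexa-1,3-dien-1-yl]methyl benzoate; 11 dioxygen
Product: 12 [(1R,4R,7S,8S)-8-(benzoyloxy)-7-(triethylsilyloxy)-2,3-dioxabicyclo[2.2.2]oct-5-en-1-yl]methyl benzoate
Conditions: O2 (1 atm), hν (visible), 5,10,15,20-tetraphenylporphyrin (1 mol %), CH2Cl2, −40 °C
Reagents that add atoms: dioxygen, O=O
Why: The photoexcited sensitiser passes its triplet energy to O2, and the singlet oxygen formed acts as a two-atom dienophile toward the C1=C6–C5=C4 diene, which the ring holds s-cis; the C1–O and C4–O bonds form in one suprafacial [4+2] event. The closest known reaction type is the photooxygenation of cyclohexa-1,3-dienes, including O-protected arene cis-dihydrodiols, to 2,3-dioxabicyclo[2.2.2]oct-5-enes. The one new ring, a six-membered 1,2-dioxene, is closed by intermolecular cycloaddition of O2 across C1 and C4 and not by cyclisation of a tether, and this creates the bicyclo[2.2.2] frame. C1 and C4 become stereocentres; their mutual cis relationship follows from suprafacial addition and their absolute sense from the face of attack. That face is set by the substrate: the C2 silyl ether stands pseudoaxial on the lower face beside the C1 terminus and the C3 benzoate lies on the same face beside C4, so O2 should enter from the upper face and the peroxide bridge should end trans to both oxygens. The step needs this facial selectivity and also chemoselectivity for [4+2] over the ene reaction at the C7 and C2 hydrogens. The locked cisoid diene (cyclohexadienes favour cycloaddition), the pseudoequatorial C2–H, which is poorly aligned for abstraction, and the low temperature in an aprotic solvent should secure both. No regiochemical question arises because O2 is symmetric; which alkene of the diene survives is decided only in step 7.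

Step 7
Reactants: 12 [(1R,4R,7S,8S)-8-(benzoyloxy)-7-(triethylsilyloxy)-2,3-dioxabicyclo[2.2.2]oct-5-en-1-yl]methyl benzoate
Product: 14 [(1S,2S,3S,6S)-3-(benzoyloxy)-2-(triethylsilyloxy)-7-oxabicyclo[4.1.0]hept-4-en-1-yl]methyl benzoate, via oxyphosphonium alkoxide betaine 13 (not isolated)
Conditions: PPh3 (1.1 equiv), CH2Cl2, −20 °C → rt
Reagents that add atoms: none
Why: Phosphine deoxygenation of a 1,4-endoperoxide to a diene mono-oxide: PPh3 attacks the peroxide oxygen on the secondary C4 (the oxygen on quaternary C1 is screened by C7 and the C2 silyl ether), and O–O heterolysis gives betaine 13. Its C1 alkoxide attacks C6 on the same face in a syn SN2′ displacement of Ph3PO from C4. The C1–O bond is never broken, so C1 keeps its configuration (the descriptor changes only by priority), C6 is set by the necessarily cis-fused closure on the face that carried the peroxide, and the alkene ends at C4=C5.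

Step 8
Reactants: 14 [(1S,2S,3S,6S)-3-(benzoyloxy)-2-(triethylsilyloxy)-7-oxabicyclo[4.1.0]hept-4-en-1-yl]methyl benzoate
Product: 15 [(1R,2S,3S,6S)-3-(benzoyloxy)-2-hydroxy-7-oxabicyclo[4.1.0]hept-4-en-1-yl]methyl benzoate
Conditions: Bu4NF (1.2 equiv), AcOH (1.2 equiv), THF, 0 °C
Reagents that add atoms: none
Why: Buffered fluoride desilylation; the acetic acid protonates the C2 alkoxide as it forms, so benzoyl migration from O3 to O2 and opening of the vinyl oxirane are suppressed. No stereocentre is touched.

## Compound list

1 | (1S,2S)-3-bromocyclohexa-3,5-diene-1,2-diol | BrC1=CC=C[C@H](O)[C@@H]1O | starting material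
2 | chlorotriethylsilane | CC[Si](Cl)(CC)CC | starting material
3 | (5S,6S)-1-bromo-5,6-bis(triethylsilyloxy)cyclohexa-1,3-diene | BrC1=CC=C[C@H](O[Si](CC)(CC)CC)[C@@H]1O[Si](CC)(CC)CC | intermediate
4 | (tributylstannyl)methanol | CCCC[Sn](CCCC)(CCCC)CO | starting material
5 | [(5S,6R)-5,6-bis(triethylsilyloxy)cyclohexa-1,3-dien-1-yl]methanol | OCC1=CC=C[C@H](O[Si](CC)(CC)CC)[C@@H]1O[Si](CC)(CC)CC | intermediate
6 | (1S,2R)-3-(hydroxymethyl)cyclohexa-3,5-diene-1,2-diol | OCC1=CC=C[C@H](O)[C@@H]1O | intermediate
7 | benzoyl chloride | O=C(Cl)c1ccccc1 | starting material
8 | [(5S,6R)-5,6-dihydroxycyclohexa-1,3-dien-1-yl]methyl benzoate (primary monobenzoate) | O=C(OCC1=CC=C[C@H](O)[C@@H]1O)c1ccccc1 | intermediate (not isolated)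
9 | [(5S,6R)-5-(benzoyloxy)-6-hydroxycyclohexa-1,3-dien-1-yl]methyl benzoate | O=C(OCC1=CC=C[C@H](OC(=O)c2ccccc2)[C@@H]1O)c1ccccc1 | intermediate
10 | [(5S,6R)-5-(benzoyloxy)-6-(triethylsilyloxy)cyclohexa-1,3-dien-1-yl]methyl benzoate | O=C(OCC1=CC=C[C@H](OC(=O)c2ccccc2)[C@@H]1O[Si](CC)(CC)CC)c1ccccc1 | intermediate
11 | dioxygen | O=O | starting material
12 | [(1R,4R,7S,8S)-8-(benzoyloxy)-7-(triethylsilyloxy)-2,3-dioxabicyclo[2.2.2]oct-5-en-1-yl]methyl benzoate | O=C(OC[C@]12OO[C@H](C=C1)[C@H](OC(=O)c1ccccc1)[C@@H]2O[Si](CC)(CC)CC)c1ccccc1 | intermediate
13 | betaine: ring-opened cyclohex-5-ene with C1 alkoxide and C4 triphenylphosphoniooxy group cis to each other, C3 benzoate and C2 triethylsilyl ether on the other face | O=C(OC[C@]1([O-])C=C[C@@H](O[P+](c2ccccc2)(c2ccccc2)c2ccccc2)[C@H](OC(=O)c2ccccc2)[C@@H]1O[Si](CC)(CC)CC)c1ccccc1 | intermediate (not isolated)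
14 | [(1S,2S,3S,6S)-3-(benzoyloxy)-2-(triethylsilyloxy)-7-oxabicyclo[4.1.0]hept-4-en-1-yl]methyl benzoate | O=C(OC[C@]12O[C@H]1C=C[C@H](OC(=O)c1ccccc1)[C@@H]2O[Si](CC)(CC)CC)c1ccccc1 | intermediate
15 | [(1R,2S,3S,6S)-3-(benzoyloxy)-2-hydroxy-7-oxabicyclo[4.1.0]hept-4-en-1-yl]methyl benzoate | O=C(OC[C@]12O[C@H]1C=C[C@H](OC(=O)c1ccccc1)[C@@H]2O)c1ccccc1 | target

## Step count and least certain steps

Total step count: 8. Longest linear sequence: 8 steps (1 to 15).

**Step 6 (key step).** Most likely failures are insufficient facial discrimination (attack syn to the C2 and C3 oxygens), a competing ene reaction at the C7 hydrogens, loss of the C3 benzoate with aromatisation of the diene under irradiation, or rearrangement of the peroxide on warming. Fallback: from 10, electrophilic epoxidation with dimethyldioxirane (acetone/CH2Cl2, −20 °C) should transfer oxygen to the trisubstituted C1=C6 alkene anti to the pseudoaxial C2 silyl ether, while the disubstituted C4=C5 alkene is deactivated by the allylic benzoate. This rejoins the route directly at 14 (no new compound, F0). Its weak point is the choice between the two alkenes, which is why it is not the main plan.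

**Step 7.** Most likely failures are phosphine attack on the C1 peroxide oxygen (which would place the oxirane on C4–C5), a Kornblum–DeLaMare-type fragmentation to a hydroxy enone, or silyl or acyl transfer to the C1 alkoxide before ring closure. Fallback: from 12, reduction of the O–O bond with thiourea in MeOH at 0 °C gives the cis-enediol [(1R,4R,5S,6S)-5-(benzoyloxy)-1,4-dihydroxy-6-(triethylsilyloxy)cyclohex-2-en-1-yl]methyl benzoate F1. Mitsunobu-type cyclodehydration (PPh3, diisopropyl azodicarboxylate, THF, 0 °C) then activates the secondary allylic C4 hydroxyl and not the tertiary C1 hydroxyl, and the C1 oxygen closes onto C6 by the same syn SN2′ path, returning to 14. The site of activation is then decided by the difference between a secondary and a tertiary alcohol instead of by the approach of phosphorus to a peroxide.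

**Step 4.** Most likely failures are incomplete discrimination between the C3 and C2 hydroxyls, over-acylation, and dehydration of the polar triol 6 during handling. Fallback: from 5, benzoylation of the C7 hydroxyl (BzCl, pyridine, 0 °C) gives [(5S,6R)-5,6-bis(triethylsilyloxy)cyclohexa-1,3-dien-1-yl]methyl benzoate F2. Buffered desilylation (Bu4NF, AcOH, THF) gives diol 8, now isolated as a lipophilic compound. Catalytic 2-aminoethyl diphenylborinate (Ph2BOCH2CH2NH2) with BzCl and i-Pr2NEt in MeCN binds the cis-diol and directs acylation to the pseudoequatorial C3 oxygen, returning to 9. This bypasses triol 6 and replaces steric differentiation by chelate-controlled activation.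

**Step 2.** Most likely failures are slow transfer of the sp3 hydroxymethyl group from tin to the hindered alkenylpalladium intermediate, with thermal [4+2] dimerisation or reduction of the bromodiene taking over. Fallback: from 3, methoxycarbonylation (Pd(OAc)2, PPh3, CO 1 atm, MeOH, Et3N, DMF, 60 °C) gives methyl (5S,6R)-5,6-bis(triethylsilyloxy)cyclohexa-1,3-diene-1-carboxylate F3, and 1,2-reduction of the ester with i-Bu2AlH (CH2Cl2, −78 °C) returns to 5.

## Further compounds

F0 | step 6 | none | none
F1 | step 7 | [(1R,4R,5S,6S)-5-(benzoyloxy)-1,4-dihydroxy-6-(triethylsilyloxy)cyclohex-2-en-1-yl]methyl benzoate | O=C(OC[C@]1(O)C=C[C@@H](O)[C@H](OC(=O)c2ccccc2)[C@@H]1O[Si](CC)(CC)CC)c1ccccc1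
F2 | step 4 | [(5S,6R)-5,6-bis(triethylsilyloxy)cyclohexa-1,3-dien-1-yl]methyl benzoate | O=C(OCC1=CC=C[C@H](O[Si](CC)(CC)CC)[C@@H]1O[Si](CC)(CC)CC)c1ccccc1
F3 | step 2 | methyl (5S,6R)-5,6-bis(triethylsilyloxy)cyclohexa-1,3-diene-1-carboxylate | COC(=O)C1=CC=C[C@H](O[Si](CC)(CC)CC)[C@@H]1O[Si](CC)(CC)CC
A1 | alternative 1 | 1-(tert-butyldimethylsilyloxymethyl)-2,3-bis(tert-butyldimethylsilyloxy)-7-oxabicyclo[4.1.0]hept-4-ene, configured as 15 | CC(C)(C)[Si](C)(C)OC[C@]12O[C@H]1C=C[C@H](O[Si](C)(C)C(C)(C)C)[C@@H]2O[Si](C)(C)C(C)(C)C
A2 | alternative 1 | 1-[(Z)-4,5,7-tris(tert-butyldimethylsilyloxy)-6-oxohept-2-enyl]thiolan-1-ium bromide, C4 and C5 of the chain configured as C3 and C2 of A1 | CC(C)(C)[Si](C)(C)OCC(=O)[C@@H](O[Si](C)(C)C(C)(C)C)[C@@H](O[Si](C)(C)C(C)(C)C)/C=C\C[S+]1CCCC1.[Br-]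
A3 | alternative 2 | methyl 7-hydroxy-4-(4-methoxybenzyloxy)-2,2-dimethyl-3a,4,7,7a-tetrahydro-1,3-benzodioxole-3a-carboxylate, trans-fused | COC(=O)[C@@]12OC(C)(C)O[C@H]1[C@@H](O)C=C[C@H]2OCc1ccc(OC)cc1
A4 | alternative 2 | methyl 5-formyl-4-[(Z)-3-iodo-1-(4-methoxybenzyloxy)prop-2-enyl]-2,2-dimethyl-1,3-dioxolane-4-carboxylate | COC(=O)[C@]1(OC(C)(C)O[C@H]1C=O)[C@H](OCc1ccc(OC)cc1)/C=C\I
A5 | alternative 3 | 3-(tert-butyldimethylsilyloxy)-6-hydroxy-2-oxocyclohex-4-en-1-yl chloroacetate | O=C1[C@@H](OC(=O)CCl)[C@@H](O)C=C[C@@H]1O[Si](C)(C)C(C)(C)C
A6 | alternative 3 | (Z)-[(3S,6S)-3-(tert-butyldimethylsilyloxy)-6-methoxy-3,6-dihydro-2H-pyran-2-ylidene]methyl chloroacetate | CO[C@@H]1C=C[C@H](O[Si](C)(C)C(C)(C)C)/C(=C/OC(=O)CCl)O1
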